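The route rests on disconnecting the C2–C1′ bond between the pyran ring and the pyrogallol B ring. In the key step a chiral hydroxy-acid/lanthanide catalyst transfers the 3,4,5-tris(benzyloxy)phenyl group from boron to C2 of an achiral chromenylium ion, creating the C2 stereocentre. The cation is released from a racemic 2-ethoxy-2H-chromene acetal whose C3 oxygen already carries the 4-(benzyloxy)benzoyl group as an enol ester (C3=C4). The step exploits the stabilisation of a C2 cation by O1 and the 5,7-dioxygenated A ring and the fact that C3 bears an acylated oxygen. One final hydrogenation then adds hydrogen to C3=C4 anti to the aryl group (2,3-cis) and removes all six benzyl groups.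

Key step: step 6

Remark: compounds 1, 3, 4 and 7 are taken as purchasable.
Remark: the sense of induction of the tartaric-acid-derived catalyst on this 3-acyloxy substrate cannot be fixed on paper; whichever enantiomer delivers the (R)-chromene is to be used.

Step 1
Reactants: 1 5-bromo-1,2,3-tris(benzyloxy)benzene
Product: 2 [3,4,5-tris(benzyloxy)phenyl]boronic acid
Conditions: n-BuLi, THF, −78 °C; B(OiPr)3, −78 °C → rt; aq. HCl
Reagents that add atoms: triisopropyl borate CC(C)OB(OC(C)C)OC(C)C; water O
Why: Bromine–lithium exchange at −78 °C should give the aryllithium, which is trapped by the borate and hydrolysed to the boronic acid (lithiation–borylation), the benzyl ethers being inert at this temperature.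

Step 2
Reactants: 3 3,5-bis(benzyloxy)phenol; 4 propargyl bromide
Product: 5 1,3-bis(benzyloxy)-5-(prop-2-yn-1-yloxy)benzene
Conditions: K2CO3, acetone, reflux
Reagents that add atoms: none
Why: Williamson ether synthesis of the phenoxide with a reactive propargylic bromide should proceed cleanly on oxygen.

Step 3
Reactants: 5 1,3-bis(benzyloxy)-5-(prop-2-yn-1-yloxy)benzene
Product: 6 5,7-bis(benzyloxy)chroman-3-one
Conditions: Me4tBuXPhosAuNTf2 (5 mol %), 2,6-dichloropyridine N-oxide (1.5 equiv), DCE, rt
Reagents that add atoms: 2,6-dichloropyridine N-oxide [O-][n+]1c(Cl)cccc1Cl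
Why: Gold-catalysed alkyne oxidation should place oxygen on the internal alkyne carbon and give an α-oxo gold carbene at the terminal carbon, which is captured by one of the two equivalent, electron-rich ortho carbons of the arene (formal C–H insertion closing the six-membered ring).

Step 4
Reactants: 6 5,7-bis(benzyloxy)chroman-3-one; 7 4-(benzyloxy)benzoyl chloride
Product: 8 5,7-bis(benzyloxy)-2H-chromen-3-yl 4-(benzyloxy)benzoate
Conditions: Et3N, DMAP (cat.), CH2Cl2, 0 °C
Reagents that add atoms: none
Why: Enolisation towards the more acidic benzylic C4 (conjugated with the A ring) followed by O-acylation should give the C3=C4 enol ester, as in enol ester formation from 2-tetralones.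

Step 5
Reactants: 8 5,7-bis(benzyloxy)-2H-chromen-3-yl 4-(benzyloxy)benzoate
Product: 9 racemic 5,7-bis(benzyloxy)-2-ethoxy-2H-chromen-3-yl 4-(benzyloxy)benzoate
Conditions: DDQ (1.1 equiv), EtOH (5 equiv), 4 Å MS, CH2Cl2, 0 °C → rt
Reagents that add atoms: ethanol CCO
Why: DDQ should abstract hydride from the allylic, oxygen-bound C2–H to give a chromenylium ion stabilised by O1 and the 5,7-dialkoxy ring, which ethanol captures at C2 (oxidative C–H alkoxylation of 2H-chromenes), while the acetal product and the benzyl ethers are oxidised much more slowly.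

Step 6
Reactants: 9 racemic 5,7-bis(benzyloxy)-2-ethoxy-2H-chromen-3-yl 4-(benzyloxy)benzoate; 2 [3,4,5-tris(benzyloxy)phenyl]boronic acid
Product: 12 (2R)-5,7-bis(benzyloxy)-2-[3,4,5-tris(benzyloxy)phenyl]-2H-chromen-3-yl 4-(benzyloxy)benzoate, via diethyl arylboronate 10 (not isolated), via chromenylium ion 11 (not isolated)
Conditions: 2, EtOH, 4 Å MS, EtOAc, rt; then 9, threo-4-(dibenzylamino)-2,3-dihydroxy-4-oxobutanoic acid (10 mol %, antipode giving (2R)-12), Ce(OTf)4 or Yb(OTf)3 (10 mol %), EtOAc, −20 → 4 °C
Reagents that add atoms: none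
Why: The diethyl boronate 10 exchanges onto the chiral α,β-dihydroxy acid to give a more Lewis-acidic chiral boronate, which together with the lanthanide triflate ionises the acetal; the ethoxide ends on boron and the resulting chiral aryl(ethoxy)boronate ate complex stays ion-paired with chromenylium ion 11, to whose C2 the aryl group then migrates from boron. The closest known reaction type is the chiral hydroxy-acid/Lewis-acid-catalysed enantioselective addition of aryl and alkenyl boronates to 2-ethoxy-2H-chromenes, a Petasis-type aryl transfer to an oxocarbenium ion. No ring is closed: the pyran ring is preformed and the step only forms the C2–aryl bond. The new C2 stereocentre (R) is set by the catalyst alone, because the cation is planar and achiral and both enantiomers of the acetal converge on it. The step needs C2-over-C4 regioselectivity and enantiofacial selectivity; the first is secured by aryl delivery from the boron that has just taken the ethoxide from C2, by the larger LUMO coefficient next to O1 and by the peri 5-benzyloxy group shielding C4, while the 5,7-dialkoxy A ring makes ionisation easy despite the C3 acyloxy group. The enol ester and the benzyl ethers should be inert to these mild Lewis-acidic conditions.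

Step 7
Reactants: 12 (2R)-5,7-bis(benzyloxy)-2-[3,4,5-tris(benzyloxy)phenyl]-2H-chromen-3-yl 4-(benzyloxy)benzoate
Product: 13 (2R,3R)-5,7-dihydroxy-2-(3,4,5-trihydroxyphenyl)chroman-3-yl 4-hydroxybenzoate [epigallocatechin 3-O-(4-hydroxybenzoate)]
Conditions: H2 (1–3 bar), 20% Pd(OH)2/C, THF/MeOH, rt
Reagents that add atoms: none
Why: Heterogeneous hydrogenation should deliver hydrogen to the C3=C4 enol ester from the face opposite the pseudoaxial C2 aryl group, so that the C3 ester oxygen ends cis to the aryl group (3R), as in the classical reduction of 3-oxygenated flav-3-enes to epi-series flavan-3-ols, and the same conditions hydrogenolyse the six benzyl ethers.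

Compound list
1 | 5-bromo-1,2,3-tris(benzyloxy)benzene | Brc1cc(OCc2ccccc2)c(OCc2ccccc2)c(OCc2ccccc2)c1 | starting material
2 | [3,4,5-tris(benzyloxy)phenyl]boronic acid | OB(O)c1cc(OCc2ccccc2)c(OCc2ccccc2)c(OCc2ccccc2)c1 | intermediate
3 | 3,5-bis(benzyloxy)phenol | Oc1cc(OCc2ccccc2)cc(OCc2ccccc2)c1 | starting material
4 | propargyl bromide (3-bromoprop-1-yne) | C#CCBr | starting material
5 | 1,3-bis(benzyloxy)-5-(prop-2-yn-1-yloxy)benzene | C#CCOc1cc(OCc2ccccc2)cc(OCc2ccccc2)c1 | intermediate
6 | 5,7-bis(benzyloxy)chroman-3-one | O=C1COc2cc(OCc3ccccc3)cc(OCc3ccccc3)c2C1 | intermediate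
7 | 4-(benzyloxy)benzoyl chloride | O=C(Cl)c1ccc(OCc2ccccc2)cc1 | starting material
8 | 5,7-bis(benzyloxy)-2H-chromen-3-yl 4-(benzyloxy)benzoate | O=C(OC1=Cc2c(OCc3ccccc3)cc(OCc3ccccc3)cc2OC1)c1ccc(OCc2ccccc2)cc1 | intermediate
9 | racemic 5,7-bis(benzyloxy)-2-ethoxy-2H-chromen-3-yl 4-(benzyloxy)benzoate | CCOC1Oc2cc(OCc3ccccc3)cc(OCc3ccccc3)c2C=C1OC(=O)c1ccc(OCc2ccccc2)cc1 | intermediate
10 | diethyl [3,4,5-tris(benzyloxy)phenyl]boronate (formed in the flask, not isolated) | CCOB(OCC)c1cc(OCc2ccccc2)c(OCc2ccccc2)c(OCc2ccccc2)c1 | intermediate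
11 | 5,7-bis(benzyloxy)-3-{[4-(benzyloxy)benzoyl]oxy}chromenylium ion (cation shown; ion-paired with the catalyst-bound ethoxyboronate, not isolated) | O=C(Oc1cc2c(OCc3ccccc3)cc(OCc3ccccc3)cc2[o+]c1)c1ccc(OCc2ccccc2)cc1 | intermediate
12 | (2R)-5,7-bis(benzyloxy)-2-[3,4,5-tris(benzyloxy)phenyl]-2H-chromen-3-yl 4-(benzyloxy)benzoate | O=C(OC1=Cc2c(OCc3ccccc3)cc(OCc3ccccc3)cc2O[C@@H]1c1cc(OCc2ccccc2)c(OCc2ccccc2)c(OCc2ccccc2)c1)c1ccc(OCc2ccccc2)cc1 | intermediate
13 | (2R,3R)-5,7-dihydroxy-2-(3,4,5-trihydroxyphenyl)chroman-3-yl 4-hydroxybenzoate | O=C(O[C@@H]1Cc2c(O)cc(O)cc2O[C@@H]1c1cc(O)c(O)c(O)c1)c1ccc(O)cc1 | target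

Total step count: 7. Longest linear sequence: 6 steps (3 → 5 → 6 → 8 → 9 → 12 → 13; step 1 is a one-step side branch).

Steps most likely to fail

Step 6. The C3 aroyloxy group crowds the reacting C2 and may weaken facial discrimination by the catalyst. Aryl transfer from the only moderately nucleophilic trialkoxyphenyl boronate may also be slow enough for uncatalysed background addition or attack at C4 to compete. Fallback: setting out from 9 and 2, a nickel(0)-catalysed, base-free coupling (Ni(cod)2, PPh3, dioxane/t-AmOH, rt to 40 °C) is used instead. Ni(0) inserts into the boronic-acid-activated C2–OEt bond and the aryl group arrives by transmetalation and reductive elimination. This should give racemic 5,7-bis(benzyloxy)-2-[3,4,5-tris(benzyloxy)phenyl]-2H-chromen-3-yl 4-(benzyloxy)benzoate F1. Preparative chiral SFC then separates 12 from (2S)-5,7-bis(benzyloxy)-2-[3,4,5-tris(benzyloxy)phenyl]-2H-chromen-3-yl 4-(benzyloxy)benzoate F2, which is set aside, and the route is rejoined at 12.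

Step 7. On palladium the double bond may migrate from C3=C4 into C2=C3 before saturation, which would erase the C2 configuration. The doubly activated (allylic and benzylic) C2–O1 bond may be hydrogenolysed, or facial selectivity may be incomplete. Fallback: setting out from 12, the C3 stereocentre is set by hydride reduction of a ketone instead of alkene hydrogenation. MeLi (2.2 equiv, THF, −78 °C) cleaves the enol ester to the lithium enolate, and an AcOH quench at −78 °C should give (2R)-5,7-bis(benzyloxy)-2-[3,4,5-tris(benzyloxy)phenyl]chroman-3-one F3 without touching C2. L-Selectride (THF, −78 °C) attacks anti to the C2 aryl group and should give (2R,3R)-5,7-bis(benzyloxy)-2-[3,4,5-tris(benzyloxy)phenyl]chroman-3-ol F4. Acylation with 7 (Et3N, DMAP, CH2Cl2) should give (2R,3R)-5,7-bis(benzyloxy)-2-[3,4,5-tris(benzyloxy)phenyl]chroman-3-yl 4-(benzyloxy)benzoate F5. Hydrogenolysis (H2, Pd(OH)2/C, THF/MeOH) then returns to the route at 13.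

Step 3. The very nucleophilic A ring may add directly to the gold-activated alkyne (6-endo hydroarylation without oxygen transfer), or the gold carbene may be oxidised a second time by the N-oxide. Fallback: setting out from 5, the thermal aryl propargyl ether Claisen cascade (PhNEt2, about 200 °C) should give 5,7-bis(benzyloxy)-2H-chromene F6. Hydroboration–oxidation (BH3·THF; NaOH, H2O2) places oxygen on C3 and should give racemic 5,7-bis(benzyloxy)chroman-3-ol F7. Dess–Martin oxidation then returns to the route at 6.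

Further compounds
F1 | step 6 | racemic 5,7-bis(benzyloxy)-2-[3,4,5-tris(benzyloxy)phenyl]-2H-chromen-3-yl 4-(benzyloxy)benzoate | O=C(OC1=Cc2c(OCc3ccccc3)cc(OCc3ccccc3)cc2OC1c1cc(OCc2ccccc2)c(OCc2ccccc2)c(OCc2ccccc2)c1)c1ccc(OCc2ccccc2)cc1
F2 | step 6 | (2S)-5,7-bis(benzyloxy)-2-[3,4,5-tris(benzyloxy)phenyl]-2H-chromen-3-yl 4-(benzyloxy)benzoate | O=C(OC1=Cc2c(OCc3ccccc3)cc(OCc3ccccc3)cc2O[C@H]1c1cc(OCc2ccccc2)c(OCc2ccccc2)c(OCc2ccccc2)c1)c1ccc(OCc2ccccc2)cc1
F3 | step 7 | (2R)-5,7-bis(benzyloxy)-2-[3,4,5-tris(benzyloxy)phenyl]chroman-3-one | O=C1Cc2c(OCc3ccccc3)cc(OCc3ccccc3)cc2O[C@@H]1c1cc(OCc2ccccc2)c(OCc2ccccc2)c(OCc2ccccc2)c1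
F4 | step 7 | (2R,3R)-5,7-bis(benzyloxy)-2-[3,4,5-tris(benzyloxy)phenyl]chroman-3-ol | O[C@@H]1Cc2c(OCc3ccccc3)cc(OCc3ccccc3)cc2O[C@@H]1c1cc(OCc2ccccc2)c(OCc2ccccc2)c(OCc2ccccc2)c1
F5 | step 7 | (2R,3R)-5,7-bis(benzyloxy)-2-[3,4,5-tris(benzyloxy)phenyl]chroman-3-yl 4-(benzyloxy)benzoate | O=C(O[C@@H]1Cc2c(OCc3ccccc3)cc(OCc3ccccc3)cc2O[C@@H]1c1cc(OCc2ccccc2)c(OCc2ccccc2)c(OCc2ccccc2)c1)c1ccc(OCc2ccccc2)cc1
F6 | step 3 | 5,7-bis(benzyloxy)-2H-chromene | C1=Cc2c(OCc3ccccc3)cc(OCc3ccccc3)cc2OC1
F7 | step 3 | racemic 5,7-bis(benzyloxy)chroman-3-ol | OC1COc2cc(OCc3ccccc3)cc(OCc3ccccc3)c2C1
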